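**Retrosynthetic overview**
1. Target ⇐ N-Ns azonine 27 (Ns→CHO swap); ring C is closed last by an intramolecular Fukuyama–Mitsunobu N–C9 alkylation.
2. Ring B and the C3=C4–C5=O enone ⇐ 5-alkynal 22 by Rh(I) cis-hydroacylation (C4–C5 bond) — the proposed new step.
3. C13/C15 syn-diol ⇐ enone 14 by CBS reduction, OH-directed epoxidation and hydride opening; the C15–H stereocentre that relayed chirality is erased by dehydrogenation and rebuilt as C15–O.
4. C12 (quaternary) and C7 ⇐ 2-alkynyl-(R)-5-methylcyclohexenone 8 by conjugate addition then α-allylation; 8 ⇐ Sonogashira of iodoenone 6 ⇐ organocatalytic annulation of crotonaldehyde and tert-butyl acetoacetate.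
5. Ring order: A (from step 1) → B (step 14) → C (step 17).

Assumption: fawcettimine-type numbering is used for orientation only (C12 quaternary ring-fusion carbon, C13 and C15 acetoxy carbons, C5 ketone, C3=C4 enone, N between C1 and C9); the SMILES is read as (3aS,4S,6S,7aS) with C5=O trans to C2 on the alkene (E).
Abbreviations: TBS = tert-butyldimethylsilyl, TBDPS = tert-butyldiphenylsilyl, Ns = 2-nitrobenzenesulfonyl.

**Route**

Step 1
Reactants: 1 (E)-but-2-enal; 2 tert-butyl 3-oxobutanoate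
Product: 5 (5R)-5-methylcyclohex-2-en-1-one, via Michael adduct 3 (not isolated), via keto ester 4 (not isolated)
Conditions: (S)-2-{bis[3,5-bis(trifluoromethyl)phenyl](trimethylsilyloxy)methyl}pyrrolidine (10 mol%), neat, rt; then TsOH·H2O (20 mol%), toluene, 80 °C
Reagents that add atoms: none
Why: Iminium-catalysed Michael addition (the (S)-diarylprolinol silyl ether shields one face of the enal β-carbon, giving the 3R adduct) followed by acid-promoted aldol condensation, tert-butyl ester cleavage and decarboxylation (organocatalytic Robinson-type annulation).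

Step 2
Reactants: 5 (5R)-5-methylcyclohex-2-en-1-one
Product: 6 (5R)-2-iodo-5-methylcyclohex-2-en-1-one
Conditions: I2, pyridine, CH2Cl2, 0 °C → rt
Reagents that add atoms: iodine, II
Why: Johnson α-iodination of an enone (pyridine conjugate addition, enolate iodination, elimination) leaves the remote C5 stereocentre untouched.

Step 3
Reactants: 6 (5R)-2-iodo-5-methylcyclohex-2-en-1-one; 7 tert-butyl(but-3-yn-1-yloxy)dimethylsilane
Product: 8 (5R)-2-[4-(TBS-oxy)but-1-yn-1-yl]-5-methylcyclohex-2-en-1-one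
Conditions: PdCl2(PPh3)2 (3 mol%), CuI (6 mol%), i-Pr2NH, THF, 0 °C → rt
Reagents that add atoms: none
Why: Sonogashira coupling of an α-iodoenone is fast at low temperature and places the future C4≡C3–C2–C1 arm on C12 before the quaternary centre is made.

Step 4
Reactants: 8 (5R)-2-[4-(TBS-oxy)but-1-yn-1-yl]-5-methylcyclohex-2-en-1-one; 9 (1,3-dioxolan-2-ylmethyl)magnesium bromide
Product: 10 {[(3S,5R)-2-[4-(TBS-oxy)but-1-yn-1-yl]-3-(1,3-dioxolan-2-ylmethyl)-5-methylcyclohex-1-en-1-yl]oxy}trimethylsilane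
Conditions: 9 (2 equiv), CuBr·SMe2 (20 mol%), TMSCl (3 equiv), DMPU, THF, −78 → −30 °C; Et3N, pentane, filtration
Reagents that add atoms: chlorotrimethylsilane, C[Si](C)(C)Cl
Why: TMSCl-accelerated copper-catalysed conjugate addition of the acetaldehyde-enolate equivalent occurs axially and trans to the pseudo-equatorial C15 methyl, setting C7, and the enolate is trapped regiospecifically as its silyl enol ether.

Step 5
Reactants: 10 silyl enol ether; 11 3-iodoprop-1-ene
Product: 13 (2S,3S,5R)-2-allyl-2-[4-(TBS-oxy)but-1-yn-1-yl]-3-(1,3-dioxolan-2-ylmethyl)-5-methylcyclohexan-1-one, via lithium enolate 12 (not isolated)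
Conditions: MeLi (1.05 equiv), THF, 0 °C; then 11, DMPU, −78 → 0 °C
Reagents that add atoms: methyllithium, [Li]C (its lithium appears only in intermediate 12)
Why: Regiospecific lithium enolate alkylation at the alkynyl-bearing α-carbon takes place anti to the neighbouring C7 substituent, so the allyl group (future C11–C9) ends trans and the alkyne cis to the C7 side chain, setting the C12 quaternary centre.

Step 6
Reactants: 13 quaternary ketone
Product: 14 (5S,6S)-6-allyl-6-[4-(TBS-oxy)but-1-yn-1-yl]-5-(1,3-dioxolan-2-ylmethyl)-3-methylcyclohex-2-en-1-one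
Conditions: IBX (2 equiv), DMSO/fluorobenzene 1:2, 70 °C
Reagents that add atoms: none
Why: IBX α,β-dehydrogenation (Nicolaou) can only engage C14–C15 because C12 is quaternary, and it deliberately erases the C15–H stereocentre once it has relayed chirality to C7 and C12.

Step 7
Reactants: 14 enone
Product: 15 (1S,5S,6S)-6-allyl-6-[4-(TBS-oxy)but-1-yn-1-yl]-5-(1,3-dioxolan-2-ylmethyl)-3-methylcyclohex-2-en-1-ol
Conditions: (R)-Me-CBS (0.3 equiv), catecholborane (2 equiv), toluene, −78 → −40 °C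
Reagents that add atoms: none
Why: Corey–Bakshi–Shibata reduction with the quaternary carbon as the large group delivers hydride to the face anti to the axial alkynyl group (also the substrate-preferred axial attack), setting C13–OH cis to the alkyne.

Step 8
Reactants: 15 allylic alcohol
Product: 16 (1R,2R,3S,4S,6S)-3-allyl-3-[4-(TBS-oxy)but-1-yn-1-yl]-4-(1,3-dioxolan-2-ylmethyl)-6-methyl-7-oxabicyclo[4.1.0]heptan-2-ol
Conditions: VO(acac)2 (5 mol%), t-BuOOH (1.5 equiv, decane), CH2Cl2, 0 °C → rt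
Reagents that add atoms: tert-butyl hydroperoxide, CC(C)(C)OO
Why: Vanadium-catalysed hydroxyl-directed epoxidation is chemoselective for the allylic alkene and delivers oxygen syn to C13–OH, which fixes the C15–O configuration.

Step 9
Reactants: 16 epoxy alcohol
Product: 17 (1S,3S,4S,5S)-4-allyl-4-[4-(TBS-oxy)but-1-yn-1-yl]-5-(1,3-dioxolan-2-ylmethyl)-1-methylcyclohexane-1,3-diol
Conditions: LiAlH4, THF, 0 °C → rt; Fieser work-up
Reagents that add atoms: none
Why: Hydride opens the trisubstituted epoxide by SN2 attack at the secondary carbon C14 (trans-diaxial opening), leaving the tertiary C15–OH cis to C13–OH.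

Step 10
Reactants: 17 diol
Product: 18 (1S,3S,4S,5S)-4-allyl-4-[4-(TBS-oxy)but-1-yn-1-yl]-5-(1,3-dioxolan-2-ylmethyl)-1-methylcyclohexane-1,3-diyl diacetate
Conditions: Ac2O (8 equiv), DMAP (1 equiv), Et3N, CH2Cl2, 40 °C
Reagents that add atoms: acetic anhydride, CC(=O)OC(C)=O
Why: DMAP-catalysed (Steglich-type) acylation esterifies both the hindered secondary and the equatorial tertiary alcohol, installing the two acetates of the target early so that no lactol can form with the later C5 aldehyde.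

Step 11
Reactants: 18 diacetate
Product: 20 (1S,3S,4S,5S)-4-[4-(TBS-oxy)but-1-yn-1-yl]-5-(1,3-dioxolan-2-ylmethyl)-4-(3-hydroxypropyl)-1-methylcyclohexane-1,3-diyl diacetate, via alkylborane 19 (not isolated)
Conditions: 9-BBN (2 equiv), THF, 0 °C → rt; then NaBO3·4H2O, H2O, rt
Reagents that add atoms: 9-borabicyclo[3.3.1]nonane, B1C2CCCC1CCC2 (boron only in intermediate 19); sodium perborate, [Na+].[O-]OB=O (oxygen source)
Why: Brown anti-Markovnikov hydroboration with 9-BBN is selective for the terminal alkene over the internal alkyne, and perborate oxidation spares the acetates.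

Step 12
Reactants: 20 primary alcohol
Product: 21 (1S,3S,4S,5S)-4-[4-(TBS-oxy)but-1-yn-1-yl]-4-[3-(TBDPS-oxy)propyl]-5-(1,3-dioxolan-2-ylmethyl)-1-methylcyclohexane-1,3-diyl diacetate
Conditions: TBDPSCl, imidazole, DMF, rt
Reagents that add atoms: tert-butyl(chloro)diphenylsilane, CC(C)(C)[Si](Cl)(c1ccccc1)c1ccccc1
Why: Standard silylation gives an acid-stable C9–O protecting group, which differentiates the two primary oxygens (C1–OTBS acid-labile, C9–OTBDPS fluoride-labile).

Step 13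
Reactants: 21 bis-silyl ether acetal
Product: 22 (1S,3S,4S,5S)-4-[3-(TBDPS-oxy)propyl]-4-(4-hydroxybut-1-yn-1-yl)-1-methyl-5-(2-oxoethyl)cyclohexane-1,3-diyl diacetate
Conditions: AcOH/THF/H2O 3:1:1, 50 °C
Reagents that add atoms: water, O
Why: Mild aqueous acetic acid hydrolyses the dioxolane and the primary TBS ether in one operation, while the TBDPS ether and both acetates (including the acid-sensitive tertiary one) survive.

Step 14
Reactants: 22 5-alkynal
Product: 23 (3E,3aS,4S,6S,7aS)-3a-[3-(TBDPS-oxy)propyl]-3-(3-hydroxypropylidene)-6-methyl-2-oxooctahydro-1H-indene-4,6-diyl diacetate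
Conditions: [Rh(dppe)]2(BF4)2 (5 mol%), acetone, 0.05 M, 60 °C
Reagents that add atoms: none
Why: Proposed new method: Rh(I)-catalysed intramolecular cis-hydroacylation, applied for the first time to an internal alkyne held on a fully substituted ring carbon so that one 5-exo acyl–alkyne coupling closes ring B against the C12 quaternary centre and fixes the enone geometry — aldehyde C–H oxidative addition to cationic Rh(I) gives an acyl–Rh(III) hydride, syn-hydrorhodation of the alkyne with Rh on the proximal carbon C4 gives a six-membered acyl-rhodacycle (chelating dppe slows decarbonylation), and C–C reductive elimination forges C4–C5 with H and acyl cis on the alkene (C5=O trans to C2, as in the target), the cis ring fusion following from the axial alkyne and equatorial CH2CHO on adjacent carbons; the closest known reaction type is the cationic Rh(I)–diphosphine cycloisomerisation of simple 5-alkynals to α-alkylidenecyclopentanones (alkyne hydroacylation).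

Step 15
Reactants: 23 hydroxy enone; 24 2-nitrobenzenesulfonamide
Product: 25 (3E,3aS,4S,6S,7aS)-3a-[3-(TBDPS-oxy)propyl]-6-methyl-3-[3-(2-nitrophenylsulfonamido)propylidene]-2-oxooctahydro-1H-indene-4,6-diyl diacetate
Conditions: 24 (4 equiv), PPh3, DIAD, THF, 0 °C → rt
Reagents that add atoms: none
Why: Fukuyama–Mitsunobu N-alkylation with excess NsNH2 gives the mono-alkylated sulfonamide at C1, where the nitrogen cannot undergo aza-Michael addition to the enone (it would need a four-membered ring).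

Step 16
Reactants: 25 Ns-amide silyl ether
Product: 26 (3E,3aS,4S,6S,7aS)-3a-(3-hydroxypropyl)-6-methyl-3-[3-(2-nitrophenylsulfonamido)propylidene]-2-oxooctahydro-1H-indene-4,6-diyl diacetate
Conditions: HF·pyridine, pyridine/THF, 0 °C → rt
Reagents that add atoms: none
Why: Buffered fluoride desilylation removes the TBDPS group without touching the acetates, the enone or the sulfonamide.

Step 17
Reactants: 26 Ns-amide alcohol
Product: 27 N-Ns azonine [(3aS,4S,6S,7aS)-hydrindan-2-one 4,6-diacetate bridged C3=CH–CH2CH2–N(Ns)–CH2CH2CH2–C3a]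
Conditions: PPh3, DIAD, toluene/THF, 2 mM (syringe-pump addition), rt
Reagents that add atoms: none
Why: Intramolecular Fukuyama–Mitsunobu alkylation of the acidic Ns-amide closes the nine-membered ring at the saturated C9 arm (no β-elimination pathway), with the ring-cis enone geometry holding the two chain ends close.

Step 18
Reactants: 27 N-Ns azonine
Product: 29 CNP0137427.1, via secondary amine 28 (not isolated)
Conditions: PhSH, K2CO3, MeCN, rt; then HCO2CH2CF3, rt
Reagents that add atoms: 2,2,2-trifluoroethyl formate, O=COCC(F)(F)F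
Why: Fukuyama denosylation (thiolate SNAr via a Meisenheimer complex, SO2 loss) frees the amine, which is N-formylated at once by the mild active formate without disturbing the acetates or the hindered trisubstituted enone.

**Compound list**
1 | (E)-but-2-enal | C/C=C/C=O | starting material
2 | tert-butyl 3-oxobutanoate | CC(=O)CC(=O)OC(C)(C)C | starting material
3 | tert-butyl (3R)-2-acetyl-3-methyl-5-oxopentanoate (C2 epimers) | CC(=O)C(C(=O)OC(C)(C)C)[C@H](C)CC=O | intermediate
4 | tert-butyl (6R)-6-methyl-2-oxocyclohex-3-ene-1-carboxylate (C1 epimers) | C[C@@H]1CC=CC(=O)C1C(=O)OC(C)(C)C | intermediate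
5 | (5R)-5-methylcyclohex-2-en-1-one | C[C@H]1CC(=O)C=CC1 | intermediate
6 | (5R)-2-iodo-5-methylcyclohex-2-en-1-one | C[C@H]1CC(=O)C(I)=CC1 | intermediate
7 | tert-butyl(but-3-yn-1-yloxy)dimethylsilane | C#CCCO[Si](C)(C)C(C)(C)C | starting material
8 | (5R)-2-[4-(tert-butyldimethylsilyloxy)but-1-yn-1-yl]-5-methylcyclohex-2-en-1-one | C[C@H]1CC(=O)C(C#CCCO[Si](C)(C)C(C)(C)C)=CC1 | intermediate
9 | (1,3-dioxolan-2-ylmethyl)magnesium bromide | Br[Mg]CC1OCCO1 | starting material
10 | {[(3S,5R)-2-[4-(tert-butyldimethylsilyloxy)but-1-yn-1-yl]-3-(1,3-dioxolan-2-ylmethyl)-5-methylcyclohex-1-en-1-yl]oxy}trimethylsilane | C[C@H]1CC(O[Si](C)(C)C)=C(C#CCCO[Si](C)(C)C(C)(C)C)[C@H](CC2OCCO2)C1 | intermediate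
11 | 3-iodoprop-1-ene | C=CCI | starting material
12 | lithium (3S,5R)-2-[4-(tert-butyldimethylsilyloxy)but-1-yn-1-yl]-3-(1,3-dioxolan-2-ylmethyl)-5-methylcyclohex-1-en-1-olate | C[C@H]1CC(O[Li])=C(C#CCCO[Si](C)(C)C(C)(C)C)[C@H](CC2OCCO2)C1 | intermediate
13 | (2S,3S,5R)-2-allyl-2-[4-(tert-butyldimethylsilyloxy)but-1-yn-1-yl]-3-(1,3-dioxolan-2-ylmethyl)-5-methylcyclohexan-1-one | C[C@H]1CC(=O)[C@](CC=C)(C#CCCO[Si](C)(C)C(C)(C)C)[C@H](CC2OCCO2)C1 | intermediate
14 | (5S,6S)-6-allyl-6-[4-(tert-butyldimethylsilyloxy)but-1-yn-1-yl]-5-(1,3-dioxolan-2-ylmethyl)-3-methylcyclohex-2-en-1-one | CC1=CC(=O)[C@](CC=C)(C#CCCO[Si](C)(C)C(C)(C)C)[C@H](CC2OCCO2)C1 | intermediate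
15 | (1S,5S,6S)-6-allyl-6-[4-(tert-butyldimethylsilyloxy)but-1-yn-1-yl]-5-(1,3-dioxolan-2-ylmethyl)-3-methylcyclohex-2-en-1-ol | CC1=C[C@H](O)[C@](CC=C)(C#CCCO[Si](C)(C)C(C)(C)C)[C@H](CC2OCCO2)C1 | intermediate
16 | (1R,2R,3S,4S,6S)-3-allyl-3-[4-(tert-butyldimethylsilyloxy)but-1-yn-1-yl]-4-(1,3-dioxolan-2-ylmethyl)-6-methyl-7-oxabicyclo[4.1.0]heptan-2-ol | C[C@@]12O[C@@H]1[C@H](O)[C@](CC=C)(C#CCCO[Si](C)(C)C(C)(C)C)[C@H](CC3OCCO3)C2 | intermediate
17 | (1S,3S,4S,5S)-4-allyl-4-[4-(tert-butyldimethylsilyloxy)but-1-yn-1-yl]-5-(1,3-dioxolan-2-ylmethyl)-1-methylcyclohexane-1,3-diol | O[C@H]1C[C@@](C)(O)C[C@@H](CC2OCCO2)[C@@]1(CC=C)C#CCCO[Si](C)(C)C(C)(C)C | intermediate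
18 | (1S,3S,4S,5S)-4-allyl-4-[4-(tert-butyldimethylsilyloxy)but-1-yn-1-yl]-5-(1,3-dioxolan-2-ylmethyl)-1-methylcyclohexane-1,3-diyl diacetate | CC(=O)O[C@H]1C[C@@](C)(OC(C)=O)C[C@@H](CC2OCCO2)[C@@]1(CC=C)C#CCCO[Si](C)(C)C(C)(C)C | intermediate
19 | (1S,3S,4S,5S)-4-[3-(9-borabicyclo[3.3.1]nonan-9-yl)propyl]-4-[4-(tert-butyldimethylsilyloxy)but-1-yn-1-yl]-5-(1,3-dioxolan-2-ylmethyl)-1-methylcyclohexane-1,3-diyl diacetate | CC(=O)O[C@H]1C[C@@](C)(OC(C)=O)C[C@@H](CC2OCCO2)[C@@]1(CCCB2C3CCCC2CCC3)C#CCCO[Si](C)(C)C(C)(C)C | intermediate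
20 | (1S,3S,4S,5S)-4-[4-(tert-butyldimethylsilyloxy)but-1-yn-1-yl]-5-(1,3-dioxolan-2-ylmethyl)-4-(3-hydroxypropyl)-1-methylcyclohexane-1,3-diyl diacetate | CC(=O)O[C@H]1C[C@@](C)(OC(C)=O)C[C@@H](CC2OCCO2)[C@@]1(CCCO)C#CCCO[Si](C)(C)C(C)(C)C | intermediate
21 | (1S,3S,4S,5S)-4-[4-(tert-butyldimethylsilyloxy)but-1-yn-1-yl]-4-[3-(tert-butyldiphenylsilyloxy)propyl]-5-(1,3-dioxolan-2-ylmethyl)-1-methylcyclohexane-1,3-diyl diacetate | CC(=O)O[C@H]1C[C@@](C)(OC(C)=O)C[C@@H](CC2OCCO2)[C@@]1(CCCO[Si](c2ccccc2)(c2ccccc2)C(C)(C)C)C#CCCO[Si](C)(C)C(C)(C)C | intermediate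
22 | (1S,3S,4S,5S)-4-[3-(tert-butyldiphenylsilyloxy)propyl]-4-(4-hydroxybut-1-yn-1-yl)-1-methyl-5-(2-oxoethyl)cyclohexane-1,3-diyl diacetate | CC(=O)O[C@H]1C[C@@](C)(OC(C)=O)C[C@@H](CC=O)[C@@]1(CCCO[Si](c2ccccc2)(c2ccccc2)C(C)(C)C)C#CCCO | intermediate
23 | (3E,3aS,4S,6S,7aS)-3a-[3-(tert-butyldiphenylsilyloxy)propyl]-3-(3-hydroxypropylidene)-6-methyl-2-oxooctahydro-1H-indene-4,6-diyl diacetate | CC(=O)O[C@H]1C[C@@](C)(OC(C)=O)C[C@H]2CC(=O)/C(=C/CCO)[C@@]12CCCO[Si](c1ccccc1)(c1ccccc1)C(C)(C)C | intermediate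
24 | 2-nitrobenzenesulfonamide | NS(=O)(=O)c1ccccc1[N+](=O)[O-] | starting material
25 | (3E,3aS,4S,6S,7aS)-3a-[3-(tert-butyldiphenylsilyloxy)propyl]-6-methyl-3-[3-(2-nitrophenylsulfonamido)propylidene]-2-oxooctahydro-1H-indene-4,6-diyl diacetate | CC(=O)O[C@H]1C[C@@](C)(OC(C)=O)C[C@H]2CC(=O)/C(=C/CCNS(=O)(=O)c3ccccc3[N+](=O)[O-])[C@@]12CCCO[Si](c1ccccc1)(c1ccccc1)C(C)(C)C | intermediate
26 | (3E,3aS,4S,6S,7aS)-3a-(3-hydroxypropyl)-6-methyl-3-[3-(2-nitrophenylsulfonamido)propylidene]-2-oxooctahydro-1H-indene-4,6-diyl diacetate | CC(=O)O[C@H]1C[C@@](C)(OC(C)=O)C[C@H]2CC(=O)/C(=C/CCNS(=O)(=O)c3ccccc3[N+](=O)[O-])[C@@]12CCCO | intermediate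
27 | N-(2-nitrophenylsulfonyl) azonine: (3aS,4S,6S,7aS)-6-methyl-2-oxohydrindane-4,6-diyl diacetate bridged C3=CH–CH2CH2–N(Ns)–CH2CH2CH2–C3a, E-enone | CC(=O)O[C@H]1C[C@@](C)(OC(C)=O)C[C@H]2CC(=O)/C3=C/CCN(S(=O)(=O)c4ccccc4[N+](=O)[O-])CCC[C@@]321 | intermediate
28 | N-H azonine: same skeleton as 27 with free secondary amine | CC(=O)O[C@H]1C[C@@](C)(OC(C)=O)C[C@H]2CC(=O)/C3=C/CCNCCC[C@@]321 | intermediate
29 | CNP0137427.1: (3aS,4S,6S,7aS)-6-methyl-2-oxohydrindane-4,6-diyl diacetate bridged C3=CH–CH2CH2–N(CHO)–CH2CH2CH2–C3a, E-enone | CC(=O)O[C@H]1C[C@@](C)(OC(C)=O)C[C@H]2CC(=O)/C3=C/CCN(C=O)CCC[C@@]321 | target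

**Step count and risks**
Total step count: 18. Longest linear sequence: 18 steps (1/2 → 29; compounds 7, 9, 11 and 24 are bought).

Three steps most likely to fail:

Step 14 (proposed new step). The alkyne sits on a quaternary carbon, so hydrorhodation at C4 may be slow and decarbonylation or the endo mode could compete. Fallback with known chemistry, setting out from 22 and coming back at 23: a Ni(cod)2/PBu3-catalysed reductive ynal cyclisation with Et3SiH (Montgomery type; syn addition gives the same alkene geometry) gives the C5 triethylsilyl ether of the cyclised allylic alcohol F3. HF·pyridine at 0 °C then removes the triethylsilyl group selectively to give the C5 allylic alcohol F4, and MnO2 in CH2Cl2 oxidises only this allylic alcohol to enone 23.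

Step 4. The acetal Grignard is a sluggish donor and the 2-alkynyl enone is an untested acceptor. Fallback setting out from 8 and coming back at 13 (it also replaces step 5): a different acetaldehyde-enolate equivalent, lithium bis[(Z)-2-ethoxyvinyl]cuprate (from (Z)-1-ethoxy-2-(tributylstannyl)ethene, n-BuLi and CuI), is added with TMSCl to give the (Z)-2-ethoxyvinyl silyl enol ether F1. MeLi then allyl iodide convert it into the (Z)-2-ethoxyvinyl allyl ketone F2, and ethylene glycol with PPTS exchanges the enol ether for the dioxolane to give 13.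

Step 17. Nine-membered ring closure may lose out to oligomerisation under Mitsunobu conditions. Fallback setting out from 26 and coming back at 27: the redox-condensation closure is replaced by a discrete halide alkylation; I2/PPh3/imidazole converts the C9 alcohol into the C9 primary iodide F5, and Cs2CO3 in MeCN at 2 mM and 50 °C closes the ring by SN2 attack of the sulfonamide anion to give 27.

**Further compounds**
F1 | step 4 | (Z)-2-ethoxyvinyl silyl enol ether: {[(3S,5R)-2-[4-(tert-butyldimethylsilyloxy)but-1-yn-1-yl]-3-[(Z)-2-ethoxyvinyl]-5-methylcyclohex-1-en-1-yl]oxy}trimethylsilane | C[C@H]1CC(O[Si](C)(C)C)=C(C#CCCO[Si](C)(C)C(C)(C)C)[C@H](/C=C\OCC)C1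
F2 | step 4 | (Z)-2-ethoxyvinyl allyl ketone: (2S,3S,5R)-2-allyl-2-[4-(tert-butyldimethylsilyloxy)but-1-yn-1-yl]-3-[(Z)-2-ethoxyvinyl]-5-methylcyclohexan-1-one | C[C@H]1CC(=O)[C@](CC=C)(C#CCCO[Si](C)(C)C(C)(C)C)[C@H](/C=C\OCC)C1
F3 | step 14 | C5 triethylsilyl ether of the cyclised allylic alcohol: (3E,3aS,4S,6S,7aR)-3a-[3-(tert-butyldiphenylsilyloxy)propyl]-3-(3-hydroxypropylidene)-6-methyl-2-(triethylsilyloxy)octahydro-1H-indene-4,6-diyl diacetate (C2 epimers) | CC(=O)O[C@H]1C[C@@](C)(OC(C)=O)C[C@H]2CC(O[Si](CC)(CC)CC)/C(=C/CCO)[C@@]12CCCO[Si](c1ccccc1)(c1ccccc1)C(C)(C)C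
F4 | step 14 | C5 allylic alcohol: (3E,3aS,4S,6S,7aR)-3a-[3-(tert-butyldiphenylsilyloxy)propyl]-2-hydroxy-3-(3-hydroxypropylidene)-6-methyloctahydro-1H-indene-4,6-diyl diacetate (C2 epimers) | CC(=O)O[C@H]1C[C@@](C)(OC(C)=O)C[C@H]2CC(O)/C(=C/CCO)[C@@]12CCCO[Si](c1ccccc1)(c1ccccc1)C(C)(C)C
F5 | step 17 | C9 primary iodide: (3E,3aS,4S,6S,7aS)-3a-(3-iodopropyl)-6-methyl-3-[3-(2-nitrophenylsulfonamido)propylidene]-2-oxooctahydro-1H-indene-4,6-diyl diacetate | CC(=O)O[C@H]1C[C@@](C)(OC(C)=O)C[C@H]2CC(=O)/C(=C/CCNS(=O)(=O)c3ccccc3[N+](=O)[O-])[C@@]12CCCI
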